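## Retrosynthetic overview

1. Target ⇒ Cα–Cβ disconnection of the dihydrochalcone (the new step): the chromene methyl ketone plus para-quinone methide released from 4-hydroxybenzyl alcohol.
2. Pyran ring ⇒ 3-prenyl-2,4-dihydroxyacetophenone plus prenal (condensation, then oxa-6π closure at C5); C3 is blocked, so only the linear chromene can form.
3. C3–prenyl bond ⇒ aromatic Claisen rearrangement of the 4-O-(1,1-dimethylallyl) ether, made from 2,4-dihydroxyacetophenone and 3-chloro-3-methylbut-1-yne, then Lindlar reduction.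
4. Ring order: both benzene rings are bought; the only ring formed is the pyran ring (step 4).

Assumption: the target has no stereocentre and no stereogenic double bond, so it is achiral; "single enantiomer" is met by the one constitution drawn, and the route only has to control regiochemistry.

## Route

Step 1
Reactants: 1 1-(2,4-dihydroxyphenyl)ethan-1-one; 2 3-chloro-3-methylbut-1-yne
Product: 3 1-[2-hydroxy-4-(2-methylbut-3-yn-2-yloxy)phenyl]ethan-1-one
Conditions: K2CO3 (1.5 equiv), KI (10 mol%), CuI (5 mol%), acetone, reflux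
Reagents that add atoms: 3-chloro-3-methylbut-1-yne (2), CC(C)(Cl)C#C
Why: Copper-assisted Williamson-type O-propargylation occurs only at the more acidic, non-chelated 4-OH because the 2-OH is locked in a hydrogen bond to the ketone.

Step 2
Reactants: 3 1-[2-hydroxy-4-(2-methylbut-3-yn-2-yloxy)phenyl]ethan-1-one
Product: 4 1-[2-hydroxy-4-(2-methylbut-3-en-2-yloxy)phenyl]ethan-1-one
Conditions: H2 (1 atm), Lindlar cat., quinoline, EtOAc, rt
Reagents that add atoms: none
Why: Lindlar semihydrogenation of a terminal alkyne stops at the alkene and leaves the aryl ketone and the aryl ether untouched.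

Step 3
Reactants: 4 1-[2-hydroxy-4-(2-methylbut-3-en-2-yloxy)phenyl]ethan-1-one
Product: 6 1-[2,4-dihydroxy-3-(3-methylbut-2-en-1-yl)phenyl]ethan-1-one, via Claisen dienone 5 (not isolated)
Conditions: PhNEt2, 130 °C, 3 h
Reagents that add atoms: none
Why: The aromatic Claisen rearrangement ([3,3]) of the tertiary allyl ether delivers a linear prenyl group to carbon, and the bond fixation caused by the chelated 2-hydroxy ketone directs it to C3 (between the two oxygens) through dienone 5, which tautomerises to the phenol.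

Step 4
Reactants: 6 1-[2,4-dihydroxy-3-(3-methylbut-2-en-1-yl)phenyl]ethan-1-one; 7 3-methylbut-2-enal
Product: 9 1-[7-hydroxy-2,2-dimethyl-8-(3-methylbut-2-en-1-yl)-2H-chromen-6-yl]ethan-1-one, via ortho-quinone methide 8 (not isolated)
Conditions: EDDA (20 mol%), xylene, 140 °C
Reagents that add atoms: 3-methylbut-2-enal (7), CC(C)=CC=O
Why: Amine-catalysed Knoevenagel-type condensation of the phenol carbon with prenal, then oxa-6π electrocyclisation of quinone methide 8 (formal [3+3] chromenylation); with C3 blocked by the prenyl group the only position ortho to the free 4-OH is C5, so only the linear 2H-chromene can form.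

Step 5
Reactants: 9 1-[7-hydroxy-2,2-dimethyl-8-(3-methylbut-2-en-1-yl)-2H-chromen-6-yl]ethan-1-one; 10 4-(hydroxymethyl)phenol
Product: 12 1-[7-hydroxy-2,2-dimethyl-8-(3-methylbut-2-en-1-yl)-2H-chromen-6-yl]-3-(4-hydroxyphenyl)propan-1-one, via para-quinone methide 11 (not isolated)
Conditions: KOtBu (3.5 equiv), 10 (1.5 equiv, syringe pump over 8 h), t-AmOH, 100 °C, Ar; then aq. NH4Cl
Reagents that add atoms: 4-(hydroxymethyl)phenol (10), OCc1ccc(O)cc1
Why: Proposed new method: redox-neutral dehydrative α-(4-hydroxybenzyl)ation of a methyl ketone, in which the phenoxide of 10 loses hydroxide by 1,6-elimination at 100 °C to give para-quinone methide 11 in low steady-state concentration, the potassium enolate of 9 adds to its exocyclic CH2 in a 1,6-conjugate (vinylogous Michael) addition, and rearomatisation to the free 4-hydroxyphenyl group drives the step; O-adducts of 11 revert to 11 whereas the C–C adduct cannot, ring A of 9 has no free position ortho or para to oxygen, and no hydride, metal or acid is present, so the prenyl and chromene alkenes survive; the closest known reaction types are the 1,6-addition of enolates and enamines to stabilised (δ-aryl, 2,6-di-tert-butyl) para-quinone methides and the metal-catalysed hydrogen-borrowing α-benzylation of acetophenones with benzyl alcohols.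

## Compound list

1 | 1-(2,4-dihydroxyphenyl)ethan-1-one (2,4-dihydroxyacetophenone) | CC(=O)c1ccc(O)cc1O | starting material
2 | 3-chloro-3-methylbut-1-yne | CC(C)(Cl)C#C | starting material
3 | 1-[2-hydroxy-4-(2-methylbut-3-yn-2-yloxy)phenyl]ethan-1-one | CC(=O)c1ccc(OC(C)(C)C#C)cc1O | intermediate
4 | 1-[2-hydroxy-4-(2-methylbut-3-en-2-yloxy)phenyl]ethan-1-one | CC(=O)c1ccc(OC(C)(C)C=C)cc1O | intermediate
5 | 4-acetyl-5-hydroxy-6-(3-methylbut-2-en-1-yl)cyclohexa-2,4-dien-1-one (Claisen dienone, racemic, transient) | CC(=O)C1=C(O)C(CC=C(C)C)C(=O)C=C1 | intermediate (not isolated)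
6 | 1-[2,4-dihydroxy-3-(3-methylbut-2-en-1-yl)phenyl]ethan-1-one | CC(=O)c1ccc(O)c(CC=C(C)C)c1O | intermediate
7 | 3-methylbut-2-enal (prenal) | CC(C)=CC=O | starting material
8 | (6Z)-4-acetyl-3-hydroxy-2-(3-methylbut-2-en-1-yl)-6-(3-methylbut-2-en-1-ylidene)cyclohexa-2,4-dien-1-one (ortho-quinone methide) | CC(=O)C1=C/C(=C/C=C(C)C)C(=O)C(CC=C(C)C)=C1O | intermediate (not isolated)
9 | 1-[7-hydroxy-2,2-dimethyl-8-(3-methylbut-2-en-1-yl)-2H-chromen-6-yl]ethan-1-one | CC(=O)c1cc2C=CC(C)(C)Oc2c(CC=C(C)C)c1O | intermediate
10 | 4-(hydroxymethyl)phenol (4-hydroxybenzyl alcohol) | OCc1ccc(O)cc1 | starting material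
11 | 4-methylidenecyclohexa-2,5-dien-1-one (para-quinone methide) | C=C1C=CC(=O)C=C1 | intermediate (not isolated)
12 | 1-[7-hydroxy-2,2-dimethyl-8-(3-methylbut-2-en-1-yl)-2H-chromen-6-yl]-3-(4-hydroxyphenyl)propan-1-one | CC(C)=CCc1c(O)c(C(=O)CCc2ccc(O)cc2)cc2c1OC(C)(C)C=C2 | target

## Step count and risk

Total step count: 5. Longest linear sequence: 5 steps (1 → 3 → 4 → 6 → 9 → 12); all other inputs are commercial.

The three steps most likely to fail:

**Step 5 (the proposed new step).** The risks are slow release of 11, self-condensation of 10 (the reason for slow addition) and a second benzylation at the α-carbon of 12. The fallback uses known chemistry, sets out from 9 and comes back to the route at 12. Claisen–Schmidt condensation of 9 with commercial 4-(methoxymethoxy)benzaldehyde (COCOc1ccc(C=O)cc1; KOH, EtOH/H2O, rt) gives (2E)-1-[7-hydroxy-2,2-dimethyl-8-(3-methylbut-2-en-1-yl)-2H-chromen-6-yl]-3-[4-(methoxymethoxy)phenyl]prop-2-en-1-one F1. Copper hydride 1,4-reduction ([(Ph3P)CuH]6 cat., PMHS, t-BuOH, toluene, rt) reduces only the enone C=C and gives 1-[7-hydroxy-2,2-dimethyl-8-(3-methylbut-2-en-1-yl)-2H-chromen-6-yl]-3-[4-(methoxymethoxy)phenyl]propan-1-one F2. Brief treatment with HCl in MeOH at 45 °C removes the MOM group and gives 12.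

**Step 3.** The risks are the C5-prenyl regioisomer and thermal loss of isoprene from the tertiary ether. The fallback sets out from 1 and comes back at 6, replacing the sigmatropic route (steps 1–3) by cross-coupling. Iodination of 1 (I2, HIO3, EtOH/H2O, 40 °C) between the two hydroxyl groups gives 1-(2,4-dihydroxy-3-iodophenyl)ethan-1-one F3. Stille coupling with commercial tributyl(3-methylbut-2-en-1-yl)stannane (CCCC[Sn](CCCC)(CCCC)CC=C(C)C; Pd(PPh3)4, DMF, 90 °C) then transfers the linear prenyl group and gives 6.

**Step 4.** The risk is that C5, para to the chelated hydroxyl, condenses only sluggishly with prenal. The fallback sets out from 6 and comes back at 9. O-Alkylation of the free 4-OH of 6 with 2 (K2CO3, KI, CuI, acetone, reflux) gives 1-[2-hydroxy-3-(3-methylbut-2-en-1-yl)-4-(2-methylbut-3-yn-2-yloxy)phenyl]ethan-1-one F4. Heating F4 in PhNEt2 at 190 °C triggers the propargyl Claisen rearrangement to C5, the only free ortho position, and closes the pyran ring through the same quinone methide 8 to give 9.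

Further compounds
F1 | step 5 | (2E)-1-[7-hydroxy-2,2-dimethyl-8-(3-methylbut-2-en-1-yl)-2H-chromen-6-yl]-3-[4-(methoxymethoxy)phenyl]prop-2-en-1-one | CC(C)=CCc1c(O)c(C(=O)/C=C/c2ccc(OCOC)cc2)cc2c1OC(C)(C)C=C2
F2 | step 5 | 1-[7-hydroxy-2,2-dimethyl-8-(3-methylbut-2-en-1-yl)-2H-chromen-6-yl]-3-[4-(methoxymethoxy)phenyl]propan-1-one | CC(C)=CCc1c(O)c(C(=O)CCc2ccc(OCOC)cc2)cc2c1OC(C)(C)C=C2
F3 | step 3 | 1-(2,4-dihydroxy-3-iodophenyl)ethan-1-one | CC(=O)c1ccc(O)c(I)c1O
F4 | step 4 | 1-[2-hydroxy-3-(3-methylbut-2-en-1-yl)-4-(2-methylbut-3-yn-2-yloxy)phenyl]ethan-1-one | CC(=O)c1ccc(OC(C)(C)C#C)c(CC=C(C)C)c1O
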